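Assumption: Marchantin A has no stereocentres and is not configurationally stable as atropisomers at room temperature, so the SMILES describes an achiral compound and no stereocontrol is needed. The route has not been run; conditions are proposed from standard precedent for each reaction type.

## Retrosynthetic overview

1. Marchantin A ⇐ its tri-O-methyl ether (BBr3) ⇐ macrocyclic stilbene (hydrogenation).
2. The 18-membered ring is closed last, at the B–C two-carbon bridge, by intramolecular McMurry coupling of a dialdehyde (ring B CHO + ring C CHO).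
3. Those two aldehydes are also the SNAr activating groups used to build both diaryl ethers (A–O–B from 4-fluorobenzaldehyde, C–O–D from 2-fluoro-3-methoxybenzaldehyde).
4. The D–A two-carbon bridge comes from Sonogashira coupling (ring D iodide + ring A alkyne), then aldehyde-sparing hydrogenation.
5. Order: C–O–D ether → D–A bridge → A–O–B ether → macrocycle (the only ring formed; all four arenes are purchased).

## Route

**Step 1**
Reactants: 1, 3-hydroxy-4,5-dimethoxybenzaldehyde; 2, dimethyl (1-diazo-2-oxopropyl)phosphonate (Ohira–Bestmann reagent)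
Product: 3, 5-ethynyl-2,3-dimethoxyphenol
Conditions: 2 (1.5 equiv), K2CO3 (3 equiv), MeOH, 0 °C → rt
Reagents that add atoms: Ohira–Bestmann reagent (2), CC(=O)C(=[N+]=[N-])P(=O)(OC)OC, supplies the terminal alkyne carbon
Why: Seyferth–Gilbert homologation (Ohira–Bestmann variant) converts ArCHO to ArC≡CH; the phenoxide is meta to the aldehyde and does not deactivate it. No stereocentre.

**Step 2**
Reactants: 4, 2-fluoro-3-methoxybenzaldehyde; 5, 3-iodophenol
Product: 6, 2-(3-iodophenoxy)-3-methoxybenzaldehyde (C–O–D ether)
Conditions: K2CO3, DMF, 120 °C, Ar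
Reagents that add atoms: 3-iodophenol (5), Oc1cccc(I)c1
Why: SNAr; the fluoride is ortho to the formyl group, which stabilises the Meisenheimer intermediate, and the aryl iodide is inert without a metal catalyst.

**Step 3**
Reactants: 3, 5-ethynyl-2,3-dimethoxyphenol; 6, 2-(3-iodophenoxy)-3-methoxybenzaldehyde
Product: 7, 2-{3-[(3-hydroxy-4,5-dimethoxyphenyl)ethynyl]phenoxy}-3-methoxybenzaldehyde
Conditions: PdCl2(PPh3)2 (3 mol%), CuI (5 mol%), Et3N/THF, degassed, rt → 40 °C
Reagents that add atoms: alkyne 3, C#Cc1cc(O)c(OC)c(OC)c1
Why: Sonogashira coupling of an aryl iodide with a terminal alkyne; it tolerates the free phenol and the aldehyde and installs both carbons of the D–A bridge.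

**Step 4**
Reactants: 7
Product: 8, 2-{3-[2-(3-hydroxy-4,5-dimethoxyphenyl)ethyl]phenoxy}-3-methoxybenzaldehyde
Conditions: H2 (1 atm), 10% Pd/C, Ph2S (cat.), EtOAc, rt
Reagents that add atoms: none (H2 only)
Why: Chemoselective heterogeneous hydrogenation; sulfide-poisoned Pd/C saturates the diaryl alkyne while leaving the aromatic aldehyde intact.

**Step 5**
Reactants: 8; 9, 4-fluorobenzaldehyde
Product: 10, 2-(3-{2-[3-(4-formylphenoxy)-4,5-dimethoxyphenyl]ethyl}phenoxy)-3-methoxybenzaldehyde (open-chain dialdehyde)
Conditions: K2CO3, DMF, 120 °C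
Reagents that add atoms: 4-fluorobenzaldehyde (9), O=Cc1ccc(F)cc1
Why: SNAr of the ring A phenoxide on a para-formyl-activated aryl fluoride forms the A–O–B ether; neither aldehyde is enolisable, and the alkyne is already saturated, so base-promoted phenoxide addition to it is not an issue.

**Step 6**
Reactants: 10
Product: 11, macrocyclic stilbene (tri-O-methyl-dehydromarchantin A, B–CH=CH–C bridge, E/Z mixture)
Conditions: TiCl4, Zn, pyridine, THF, reflux; syringe-pump addition of 10 over ~20 h (final ~2 mM)
Reagents that add atoms: none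
Why: Intramolecular McMurry reductive coupling of the two aryl aldehydes under high dilution closes the 18-membered ring; aryl ethers are inert to low-valent Ti, and the alkene geometry is irrelevant because it is hydrogenated next.

**Step 7**
Reactants: 11
Product: 12, marchantin A tri-O-methyl ether
Conditions: H2 (1 atm), 10% Pd/C, EtOAc/EtOH, rt
Reagents that add atoms: none (H2 only)
Why: Catalytic hydrogenation of the stilbene C=C; diaryl and methyl ethers are not hydrogenolysed. No stereocentre is created.

**Step 8**
Reactants: 12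
Product: 13, marchantin A
Conditions: BBr3 (8 equiv), CH2Cl2, −78 °C → rt; then MeOH/H2O, work-up under Ar
Reagents that add atoms: none
Why: Lewis-acid (BBr3) cleavage of the three aryl methyl ethers; the diaryl ether linkages are stable to BBr3.

## Compound list

1 | 3-hydroxy-4,5-dimethoxybenzaldehyde | O=Cc1cc(O)c(OC)c(OC)c1 | starting material
2 | dimethyl (1-diazo-2-oxopropyl)phosphonate | CC(=O)C(=[N+]=[N-])P(=O)(OC)OC | starting material (reagent)
3 | 5-ethynyl-2,3-dimethoxyphenol | C#Cc1cc(O)c(OC)c(OC)c1 | intermediate
4 | 2-fluoro-3-methoxybenzaldehyde | O=Cc1cccc(OC)c1F | starting material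
5 | 3-iodophenol | Oc1cccc(I)c1 | starting material
6 | 2-(3-iodophenoxy)-3-methoxybenzaldehyde | O=Cc1cccc(OC)c1Oc1cccc(I)c1 | intermediate
7 | 2-{3-[(3-hydroxy-4,5-dimethoxyphenyl)ethynyl]phenoxy}-3-methoxybenzaldehyde | O=Cc1cccc(OC)c1Oc1cccc(c1)C#Cc1cc(O)c(OC)c(OC)c1 | intermediate
8 | 2-{3-[2-(3-hydroxy-4,5-dimethoxyphenyl)ethyl]phenoxy}-3-methoxybenzaldehyde | O=Cc1cccc(OC)c1Oc1cccc(c1)CCc1cc(O)c(OC)c(OC)c1 | intermediate
9 | 4-fluorobenzaldehyde | O=Cc1ccc(F)cc1 | starting material
10 | 2-(3-{2-[3-(4-formylphenoxy)-4,5-dimethoxyphenyl]ethyl}phenoxy)-3-methoxybenzaldehyde | O=Cc1ccc(cc1)Oc1cc(cc(OC)c1OC)CCc1cccc(c1)Oc1c(C=O)cccc1OC | intermediate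
11 | macrocyclic stilbene (E/Z), tri-O-methyl-dehydromarchantin A | COc1cc2cc(c1OC)Oc1ccc(cc1)C=Cc1cccc(OC)c1Oc1cccc(c1)CC2 | intermediate
12 | marchantin A tri-O-methyl ether | COc1cc2cc(c1OC)Oc1ccc(cc1)CCc1cccc(OC)c1Oc1cccc(c1)CC2 | intermediate
13 | marchantin A | Oc1cc2cc(c1O)Oc1ccc(cc1)CCc1cccc(O)c1Oc1cccc(c1)CC2 | target

## Summary

Total step count: 8.
Longest linear sequence: 7 (steps 1, 3, 4, 5, 6, 7, 8; step 2 is a one-step side branch).

Three steps most likely to fail, with fallbacks:

1. **Step 6, McMurry macrocyclisation** (risk: oligomers or pinacol instead of the 18-membered ring). Fallback: reduce dialdehyde 10 to the diol, convert to the bis(benzyl bromide), and close the ring by intramolecular Wurtz-type coupling (Na, catalytic tetraphenylethylene, THF, high dilution). This gives 12 directly with the saturated bridge.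
2. **Step 2, SNAr on 2-fluoro-3-methoxybenzaldehyde** (risk: the fluoride is hindered and activated only by one ortho CHO). Fallback: reverse the polarity. Use o-vanillin (2-hydroxy-3-methoxybenzaldehyde) as the nucleophile in a Cu-mediated Chan–Lam coupling with 3-iodophenylboronic acid, or an Ullmann coupling with excess 1,3-diiodobenzene, to reach the same 6.
3. **Step 4, aldehyde-sparing alkyne hydrogenation** (risk: over-reduction of the ArCHO or a stalled reaction). Fallback: avoid the alkyne entirely. Methylenate 1 to 5-vinyl-2,3-dimethoxyphenol (Wittig), hydroborate with 9-BBN, and run a B-alkyl Suzuki–Miyaura coupling with iodide 6 to give 8 directly with the saturated bridge.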